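The gamma run reads 35.7 % mono adduct at 20.0 min, yet its partner, the limiting reagent, allows 57.6 %. The mono adduct still rises at the last reading of each run.

| flask | starting material | partner | remark | time |
|---|---|---|---|---|
| epsilon | 59 mM | 56.4 mM | run made earlier |  |
| gamma | 98 mM | 56.4 mM | run made earlier |  |
| eta | 47 mM | 84 mM | run made earlier |  |
| Thursday's | 47 mM | 56.4 mM |  | 30 min |
| Sunday's | 80 mM | 150 mM |  | 30 min |

| run | time / min | mono adduct / % |
|---|---|---|
| epsilon | 5.00 | 25.2 |
| epsilon | 10.0 | 36.5 |
| epsilon | 15.0 | 40.8 |
| epsilon | 20.0 | 43.1 |
| gamma | 1.50 | 8.8 |
| gamma | 4.00 | 20.8 |
| gamma | 10.0 | 31.1 |
| gamma | 20.0 | 35.7 |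
| eta | 5.00 | 38.5 |
| eta | 10.0 | 50.8 |
| eta | 15.0 | 57.1 |
| eta | 20.0 | 61.8 |

(readings scatter by 1 percentage point)

1. which of the two ends with the higher amount of mono adduct, in percent of the starting material charged ("neither" if they lie within 2 percentage points) (Thursday's / Sunday's / neither)
2. mono adduct at the end, in percent of the starting material charged, Thursday's
3. mono adduct at the end, in percent of the starting material charged, Sunday's

- what was read earlier has a scatter of 1 percentage point, one standard deviation
- what may be going on: partner -> decomposed reagent; partner + tris adduct -> tetra adduct; starting material + partner -> mono adduct; partner + double product -> tris adduct; partner + mono adduct -> double product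

I build the flask in steps. With the main step by itself, one partner makes one mono adduct, so Thursday's, at 1.20 equivalents, and Sunday's, at 1.88, allow full conversion.

Now I add decomposition of the partner. Decomposition goes with partner, addition with partner times starting material. Their ratio holds neither partner nor time, and it grows as starting material falls. Summed in logarithms, the partner charge equals the conversion in mM plus a constant times the decades of starting material lost. Gamma spends 35.0 mM on addition, so the waste per decade, partner lost for each tenfold fall in starting material, reads 112 mM. It reads high, since I count gamma's remaining partner as spent.

Converting half of Thursday's starting material costs 57.1 mM by this high reading, close to its charge of 56.4 mM, so my estimate for Thursday's is about that conversion. Sunday's charge of 150 mM lies between the cost of leaving 20.0 %, 142 mM, and of leaving 16.7 %, 154 mM.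

The remaining steps take mono adduct from these conversions, and I have no measure of that from the readings.

The forecast says Sunday's, with 49 % (45 % to 53 %) and 73 % (66 % to 79 %), Sunday's “with over-addition the main uncertainty”.

The simulation gives 49.4 % for Thursday's and 79.3 % for Sunday's, so Sunday's ends higher, 6.3 percentage points above the forecast's Sunday's figure.

    partner → decomposed reagent (k = 0.0660 /min)
    partner + tris adduct → tetra adduct (k = 0.690 /M/min)
    starting material + partner → mono adduct (k = 1.50 /M/min)
    partner + double product → tris adduct (k = 2.90 /M/min)
    partner + mono adduct → double product (k = 0.0450 /M/min)

Sunday's converts 81.9 %. On Thursday's, the half-life of mono adduct by further addition, 4.6 h, is longer than the 30 min run. On Sunday's, the waste per decade predicts 82.8 mM decomposed, against 75.1 mM found. A neighbour of Sunday's, charged with 320 mM of starting material, keeps 60.5 % of it, which the rule prices at 151 mM against the 150 mM charged. That neighbour ends with 39.2 % mono adduct.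

(The numbers in the tables were generated by integration from invented constants; noise was put on by code.)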